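**Retrosynthetic overview**
1. The butenolide is attached last: C12–C13 by hydroboration/B-alkyl Suzuki coupling of a 9-vinyl trans-decalin with 3-bromofuran-2(5H)-one; C17 CH2OH comes from a C8 methyl ester and C19 CO2H from a C4 aldehyde.
2. Both rings form in one step (ring A by C4–C5, then ring B by C9–C10): a chiral primary amine/organic photoredox radical-cation bicyclisation of an acyclic α-methyl aldehyde carrying an (E)-trisubstituted alkene and a (Z)-dienoate. It sets C4, C5, C10 and C9; C8 is set by equilibration.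
3. The acyclic aldehyde comes from a tetraene ester by terminal allylic oxidation and conjugate reduction; the (Z)-dienoate comes from a Still–Gennari olefination of acrolein.
4. The phosphonate comes from homogeranyl iodide, made by Negishi carboalumination/oxirane opening of an enyne from homoprenyl bromide and lithium acetylide.

Assumption: 3-bromofuran-2(5H)-one (20) is bought; bicyclic compounds carry labdane numbering (C17 on C8, C19 = axial carbon on C4, C20 on C10); carbon building blocks are numbered reactants, so "Reagents that add atoms" lists unnumbered reagents only.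

**Step 1**
Reactants: 1 5-bromo-2-methylpent-2-ene; 2 lithium acetylide–ethylenediamine complex
Product: 3 6-methylhept-5-en-1-yne
Conditions: DMSO, 15–25 °C
Reagents that add atoms: none
Why: SN2 alkylation of the acetylide by an unhindered primary bromide in a dipolar aprotic solvent (acetylide alkylation); no stereocentre is formed.

**Step 2**
Reactants: 3 6-methylhept-5-en-1-yne; 4 oxirane
Product: 7 (3E)-4,8-dimethylnona-3,7-dien-1-ol, via alkenylalane 5 (not isolated), via lithium alanate 6 (not isolated)
Conditions: Me3Al (2 equiv), Cp2ZrCl2 (20 mol%), CH2Cl2, 0→23 °C; evaporate; n-BuLi, hexane/THF, −78 °C; oxirane, −78→23 °C; aq. HCl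
Reagents that add atoms: trimethylaluminium C[Al](C)C
Why: Negishi Zr-catalysed carboalumination adds CH3 and Al syn across the terminal alkyne (CH3 to the internal carbon), which fixes the E geometry of the future C5=C10 alkene, and the derived alanate opens oxirane with retention at the alkenyl carbon.

**Step 3**
Reactants: 7 (3E)-4,8-dimethylnona-3,7-dien-1-ol
Product: 8 (6E)-9-iodo-2,6-dimethylnona-2,6-diene
Conditions: I2, PPh3, imidazole, CH2Cl2, 0 °C
Reagents that add atoms: iodine II
Why: Appel-type iodination of the primary alcohol by SN2 displacement of the oxyphosphonium group; the alkene geometry is untouched.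

**Step 4**
Reactants: 8 (6E)-9-iodo-2,6-dimethylnona-2,6-diene; 9 methyl 2-[bis(2,2,2-trifluoroethoxy)phosphoryl]acetate
Product: 10 methyl (5E)-2-[bis(2,2,2-trifluoroethoxy)phosphoryl]-6,10-dimethylundeca-5,9-dienoate (racemic)
Conditions: 9 (1.5 equiv), NaH, DMF, 0→40 °C
Reagents that add atoms: none
Why: SN2 C-alkylation of the sodium phosphonoacetate enolate by the primary iodide (excess 9 limits dialkylation); the new stereocentre is racemic and disappears in step 5.

**Step 5**
Reactants: 10 methyl (5E)-2-[bis(2,2,2-trifluoroethoxy)phosphoryl]-6,10-dimethylundeca-5,9-dienoate; 11 prop-2-enal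
Product: 12 methyl (2Z)-2-[(3E)-4,8-dimethylnona-3,7-dien-1-yl]penta-2,4-dienoate
Conditions: KHMDS, 18-crown-6, THF, −78 °C; then 11, −78 °C
Reagents that add atoms: none
Why: Still–Gennari variant of the Horner–Wadsworth–Emmons olefination: the electron-poor bis(trifluoroethyl) phosphonate under dissociating KHMDS/18-crown-6 conditions eliminates from the kinetic adduct and gives the Z-trisubstituted enoate (ester cis to the vinyl group), the geometry that later places C11 equatorial on C9.

**Step 6**
Reactants: 12 methyl (2Z)-2-[(3E)-4,8-dimethylnona-3,7-dien-1-yl]penta-2,4-dienoate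
Product: 14 methyl (2Z)-2-[(3E,7E)-4,8-dimethyl-9-oxonona-3,7-dien-1-yl]penta-2,4-dienoate, via allylic alcohol 13 (not isolated)
Conditions: SeO2 (0.3 equiv), t-BuOOH (2.5 equiv), salicylic acid (10 mol%), CH2Cl2, 0→23 °C; then MnO2, CH2Cl2, 23 °C
Reagents that add atoms: tert-butyl hydroperoxide CC(C)(C)OO; selenium dioxide O=[Se]=O
Why: SeO2-catalysed allylic oxidation (ene reaction, then [2,3]-sigmatropic shift) is selective for the E-methyl group of the terminal isopropylidene unit, and MnO2 oxidises only the resulting allylic alcohol to the E-enal.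

**Step 7**
Reactants: 14 methyl (2Z)-2-[(3E,7E)-4,8-dimethyl-9-oxonona-3,7-dien-1-yl]penta-2,4-dienoate
Product: 15 methyl (2Z)-2-[(3E)-4,8-dimethyl-9-oxonon-3-en-1-yl]penta-2,4-dienoate (racemic)
Conditions: Hantzsch ester (1.2 equiv), Bn2NH·TFA (10 mol%), THF, 23 °C
Reagents that add atoms: none
Why: Iminium-catalysed transfer hydrogenation (Hantzsch ester hydride adds to the β-carbon of the enal iminium) reduces only the enal C=C and leaves the ester-conjugated diene and the isolated alkene; the α-stereocentre forms racemic and is erased in step 8.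

**Step 8**
Reactants: 15 methyl (2Z)-2-[(3E)-4,8-dimethyl-9-oxonon-3-en-1-yl]penta-2,4-dienoate
Product: 17 methyl (4S,5R,8R,9S,10R)-19-oxo-13,14,15,16-tetranorlabd-11-en-17-oate, via kinetic C8 epimer 16 (not isolated)
Conditions: 9-amino-9-deoxy-epi-quinine or 9-amino-9-deoxy-epi-quinidine (20 mol%, pseudo-enantiomer giving 17), TFA (40 mol%), eosin Y (2 mol%), H2O (3 equiv), DMF, 525 nm LEDs, 0 °C, Ar; then NaOMe, MeOH, 23 °C
Reagents that add atoms: none
Why: Proposed new method: an enantioselective, redox-neutral amine/organophotoredox radical-cation bicyclisation of an α-branched aldehyde, in which the primary amine condenses with racemic 15 to the (E)-enamine (erasing the labile α-centre), excited eosin Y oxidises it to an electrophilic iminium radical cation whose C4 attacks the electron-rich (E)-trisubstituted alkene 6-endo on the face left open by the quinuclidinyl(quinolyl)methyl group (chair transition state with CH3 pseudo-equatorial and the flat iminium pseudo-axial, so CHO ends 4β), the nucleophilic tertiary C10 radical closes ring B 6-endo on the β-carbon of the (Z)-dienoate through a chair–chair arrangement (trans ring fusion, vinyl equatorial on C9), the α-ester radical is reduced by the eosin radical anion and protonated, hydrolysis returns aldehyde and amine, and NaOMe equilibrates C8 to the equatorial ester; the closest known chemistry is the imidazolidinone organo-SOMO polyene cyclisation of α-unbranched aldehydes (stoichiometric Cu(II), arene terminators) combined with photoredox radical–polar crossover (Giese-type) termination.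

**Step 9**
Reactants: 17 methyl (4S,5R,8R,9S,10R)-19-oxo-13,14,15,16-tetranorlabd-11-en-17-oate
Product: 18 (4S,5R,8R,9S,10R)-17-methoxy-17-oxo-13,14,15,16-tetranorlabd-11-en-19-oic acid
Conditions: NaClO2, NaH2PO4, 2-methylbut-2-ene, t-BuOH/H2O, 23 °C
Reagents that add atoms: sodium chlorite [Na+].[O-]Cl=O
Why: Pinnick (Lindgren–Kraus) oxidation of the non-enolisable neopentyl aldehyde by chlorous acid, with 2-methylbut-2-ene trapping HOCl so that the vinyl group survives; no stereocentre is touched.

**Step 10**
Reactants: 18 (4S,5R,8R,9S,10R)-17-methoxy-17-oxo-13,14,15,16-tetranorlabd-11-en-19-oic acid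
Product: 19 (4S,5R,8R,9S,10R)-17-hydroxy-13,14,15,16-tetranorlabd-11-en-19-oic acid
Conditions: LiBH4 (3 equiv), MeOH (2 equiv), THF, 0→40 °C; aq. HCl
Reagents that add atoms: none
Why: Chemoselective borohydride ester reduction: LiBH4 reduces the methyl ester while the hindered lithium carboxylate at C19 is inert, and C8 is already the thermodynamic (equatorial) epimer.

**Step 11**
Reactants: 19 (4S,5R,8R,9S,10R)-17-hydroxy-13,14,15,16-tetranorlabd-11-en-19-oic acid; 20 3-bromofuran-2(5H)-one
Product: 22 (4S,5R,8R,9S,10R)-17-hydroxylabd-13-en-16,15-olid-19-oic acid, via tris-9-BBN adduct 21 (not isolated)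
Conditions: 9-BBN (3.5 equiv), THF, 0→40 °C; then 20, Pd(dppf)Cl2 (5 mol%), AsPh3 (10 mol%), aq. K3PO4, DMF, 23 °C; aq. HCl
Reagents that add atoms: none
Why: 9-BBN hydroborates the vinyl group anti-Markovnikov (after capping OH and CO2H as B–O species) and the B-alkyl Suzuki–Miyaura coupling with the α-bromobutenolide forms C12–C13 without touching any stereocentre.

**Compound list**
1 | 5-bromo-2-methylpent-2-ene | CC(C)=CCCBr | starting material
2 | lithium acetylide–ethylenediamine complex | [Li+].[C-]#C.NCCN | starting material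
3 | 6-methylhept-5-en-1-yne | C#CCCC=C(C)C | intermediate
4 | oxirane | C1CO1 | starting material
5 | [(1E)-2,6-dimethylhepta-1,5-dien-1-yl]dimethylalane | CC(C)=CCC/C(C)=C/[Al](C)C | intermediate
6 | lithium butyl[(1E)-2,6-dimethylhepta-1,5-dien-1-yl]dimethylaluminate | CC(C)=CCC/C(C)=C/[Al-](C)(C)CCCC.[Li+] | intermediate
7 | (3E)-4,8-dimethylnona-3,7-dien-1-ol (homogeraniol) | CC(C)=CCC/C(C)=C/CCO | intermediate
8 | (6E)-9-iodo-2,6-dimethylnona-2,6-diene (homogeranyl iodide) | CC(C)=CCC/C(C)=C/CCI | intermediate
9 | methyl 2-[bis(2,2,2-trifluoroethoxy)phosphoryl]acetate | COC(=O)CP(=O)(OCC(F)(F)F)OCC(F)(F)F | starting material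
10 | methyl (5E)-2-[bis(2,2,2-trifluoroethoxy)phosphoryl]-6,10-dimethylundeca-5,9-dienoate (racemic) | COC(=O)C(CC/C=C(\C)CCC=C(C)C)P(=O)(OCC(F)(F)F)OCC(F)(F)F | intermediate
11 | prop-2-enal (acrolein) | C=CC=O | starting material
12 | methyl (2Z)-2-[(3E)-4,8-dimethylnona-3,7-dien-1-yl]penta-2,4-dienoate | COC(=O)/C(CC/C=C(\C)CCC=C(C)C)=C\C=C | intermediate
13 | methyl (2Z)-2-[(3E,7E)-9-hydroxy-4,8-dimethylnona-3,7-dien-1-yl]penta-2,4-dienoate | COC(=O)/C(CC/C=C(\C)CC/C=C(\C)CO)=C\C=C | intermediate
14 | methyl (2Z)-2-[(3E,7E)-4,8-dimethyl-9-oxonona-3,7-dien-1-yl]penta-2,4-dienoate | COC(=O)/C(CC/C=C(\C)CC/C=C(\C)C=O)=C\C=C | intermediate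
15 | methyl (2Z)-2-[(3E)-4,8-dimethyl-9-oxonon-3-en-1-yl]penta-2,4-dienoate (racemic at the α-carbon of the aldehyde) | COC(=O)/C(CC/C=C(\C)CCCC(C)C=O)=C\C=C | intermediate
16 | methyl (4S,5R,8S,9S,10R)-19-oxo-13,14,15,16-tetranorlabd-11-en-17-oate (trans-decalin; 4α-CH3, 4β-CHO, 10β-CH3, 5α-H, 9β-vinyl, 8β-CO2CH3 axial) | C[C@]12CCC[C@](C)(C=O)[C@@H]1CC[C@H](C(=O)OC)[C@@H]2C=C | intermediate
17 | methyl (4S,5R,8R,9S,10R)-19-oxo-13,14,15,16-tetranorlabd-11-en-17-oate (as 16 but 8α-CO2CH3 equatorial, 8β-H) | C[C@]12CCC[C@](C)(C=O)[C@@H]1CC[C@@H](C(=O)OC)[C@@H]2C=C | intermediate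
18 | (4S,5R,8R,9S,10R)-17-methoxy-17-oxo-13,14,15,16-tetranorlabd-11-en-19-oic acid (4β-CO2H, 8α-CO2CH3, 9β-vinyl) | C[C@]12CCC[C@](C)(C(=O)O)[C@@H]1CC[C@@H](C(=O)OC)[C@@H]2C=C | intermediate
19 | (4S,5R,8R,9S,10R)-17-hydroxy-13,14,15,16-tetranorlabd-11-en-19-oic acid (4β-CO2H, 8α-CH2OH, 9β-vinyl) | C[C@]12CCC[C@](C)(C(=O)O)[C@@H]1CC[C@@H](CO)[C@@H]2C=C | intermediate
20 | 3-bromofuran-2(5H)-one | O=C1OCC=C1Br | starting material
21 | tris(9-BBN) adduct of 19 (C12–B alkylborane; O–B on the C17 oxygen and on the C19 carboxyl) | C[C@]12CCC[C@](C)(C(=O)OB3C4CCCC3CCC4)[C@@H]1CC[C@@H](COB3C4CCCC3CCC4)[C@@H]2CCB3C4CCCC3CCC4 | intermediate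
22 | (4S,5R,8R,9S,10R)-17-hydroxylabd-13-en-16,15-olid-19-oic acid = (1S,4aR,5S,6R,8aR)-6-(hydroxymethyl)-1,4a-dimethyl-5-[2-(2-oxo-2,5-dihydrofuran-3-yl)ethyl]decahydronaphthalene-1-carboxylic acid | C[C@]12CCC[C@](C)(C(=O)O)[C@@H]1CC[C@@H](CO)[C@@H]2CCC1=CCOC1=O | target

**Step count**
Total steps: 11. Longest linear sequence: 11 (the route is linear; 1, 2, 4, 9, 11 and 20 are bought).

**Three steps most likely to fail**

Step 8 (the proposed cascade). The weak points are:
- the enantioselectivity of an enamine whose α-substituents (CH3, CH2R) are similar in size;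
- the CHO-axial/CH3-equatorial preference at C4, which is predicted and may be only moderate;
- the oxidising power of eosin Y, which is borderline for this enamine. Rose bengal or rhodamine 6G are the first alternatives; 4CzIPN is avoided because its triplet (about 2.6 eV) would scramble the (Z)-dienoate.

Which cinchona pseudo-enantiomer (quinine- or quinidine-derived amine) gives the (4S) series must be fixed in the first experiment. The fallback uses known chemistry (a tin hydride radical chain and a resolution) and gives up catalytic asymmetric induction. It sets out from 15. Amine-catalysed α-bromination (NBS, pyrrolidine·TFA 10 mol%, CH2Cl2, −40 °C) gives methyl (2Z)-2-[(3E)-8-bromo-4,8-dimethyl-9-oxonon-3-en-1-yl]penta-2,4-dienoate F1. Slow addition of Bu3SnH/AIBN (benzene, 80 °C, 5 mM) runs the same 6-endo/6-endo cascade from the tertiary α-formyl radical and gives the racemic kinetic ester, that is 16 together with its mirror image ent-16 F2. NaOMe/MeOH then gives racemic 17, that is 17 together with ent-17 F3. Pinnick oxidation as in step 9 gives racemic 18, that is 18 together with ent-18 F4. Preparative chiral SFC separates the two acids and the route is rejoined at 18.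

Step 11 (late B-alkyl Suzuki coupling). The substrate is an unprotected hydroxy acid and the bromobutenolide is base-sensitive. The fallback replaces hydroboration/Suzuki by Heck coupling and selective reduction. It sets out from 19. Heck coupling of the vinyl group with 20 (Pd(OAc)2, P(o-tol)3, Et3N, MeCN, 80 °C) gives (4S,5R,8R,9S,10R,11E)-17-hydroxylabda-11,13-dien-16,15-olid-19-oic acid F5. Diimide (2-nitrobenzenesulfonohydrazide, Et3N, CH2Cl2, 23 °C) saturates the disubstituted C11=C12 bond and leaves the trisubstituted butenolide alkene, which comes back to the route at 22.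

Step 5 (Z-selective olefination). The phosphonate is α-branched and hindered, and any E-isomer becomes the C9 epimer after step 8. The fallback builds the alkene by stereospecific cross-coupling and bypasses 10. It sets out from 8. Alkylation of the lithium enolate of methyl acetate (LDA, THF/DMPU, −78→−20 °C) gives methyl (5E)-6,10-dimethylundeca-5,9-dienoate F6. Claisen formylation (LDA, then methyl formate) gives methyl (5E)-2-formyl-6,10-dimethylundeca-5,9-dienoate F7. NaH followed by PhNTf2 traps the chelated enolate as methyl (2Z,5E)-6,10-dimethyl-2-{[(trifluoromethanesulfonyl)oxy]methylidene}undeca-5,9-dienoate F8, with OTf cis to the ester. Stille coupling with tributyl(vinyl)stannane (Pd(PPh3)4, LiCl, THF, 60 °C) proceeds with retention and comes back to the route at 12.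

**Further compounds**
F1 | step 8 | methyl (2Z)-2-[(3E)-8-bromo-4,8-dimethyl-9-oxonon-3-en-1-yl]penta-2,4-dienoate (racemic) | COC(=O)/C(CC/C=C(\C)CCCC(C)(Br)C=O)=C\C=C
F2 | step 8 | ent-16, methyl (4R,5S,8R,9R,10S)-19-oxo-13,14,15,16-tetranorlabd-11-en-17-oate | C[C@@]12CCC[C@@](C)(C=O)[C@H]1CC[C@@H](C(=O)OC)[C@H]2C=C
F3 | step 8 | ent-17, methyl (4R,5S,8S,9R,10S)-19-oxo-13,14,15,16-tetranorlabd-11-en-17-oate | C[C@@]12CCC[C@@](C)(C=O)[C@H]1CC[C@H](C(=O)OC)[C@H]2C=C
F4 | step 8 | ent-18, (4R,5S,8S,9R,10S)-17-methoxy-17-oxo-13,14,15,16-tetranorlabd-11-en-19-oic acid | C[C@@]12CCC[C@@](C)(C(=O)O)[C@H]1CC[C@H](C(=O)OC)[C@H]2C=C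
F5 | step 11 | (4S,5R,8R,9S,10R,11E)-17-hydroxylabda-11,13-dien-16,15-olid-19-oic acid | C[C@]12CCC[C@](C)(C(=O)O)[C@@H]1CC[C@@H](CO)[C@@H]2/C=C/C1=CCOC1=O
F6 | step 5 | methyl (5E)-6,10-dimethylundeca-5,9-dienoate | COC(=O)CCC/C=C(\C)CCC=C(C)C
F7 | step 5 | methyl (5E)-2-formyl-6,10-dimethylundeca-5,9-dienoate (racemic, enolisable) | COC(=O)C(C=O)CC/C=C(\C)CCC=C(C)C
F8 | step 5 | methyl (2Z,5E)-6,10-dimethyl-2-{[(trifluoromethanesulfonyl)oxy]methylidene}undeca-5,9-dienoate | COC(=O)/C(CC/C=C(\C)CCC=C(C)C)=C\OS(=O)(=O)C(F)(F)F
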